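## The problem

Compound 25 is a 1,1,2,4-tetrasubstituted cyclohexene carrying two 3-(2-methylbut-3-en-2-yl)indol-5-yl units. Indole B sits directly on C2. Indole A is held through an E-ethenyl spacer on the quaternary carbon C1, which also bears a methyl group. The only stereocentres are C1 (all-carbon quaternary) and the neighbouring C2 (tertiary, allylic and benzylic), with the aryl group on C2 trans to the ethenyl arm on C1 and the absolute configuration 1S,2R. A quaternary centre cannot be corrected later and C2 has no handle for equilibration, so neither centre can usefully be built under control of the other. Both should arise in one event, the relative configuration from an alkene geometry and the absolute one from an external chiral agent. The ring double bond must lie at C3=C4 and not at the equally substituted C4=C5, so its position has to be fixed by structure and not by thermodynamics. The fragile parts are the two free 3-tert-alkyl indoles (acid, oxidants, electrophiles), the styryl and ring alkenes, and above all the terminal vinyl groups, which would not survive diimide or a Heck step and whose parent allyl cation would bond through its primary end. What makes a short solution possible is that C1 and C2 with their trans substituents are the α- and β-carbons of an (E)-2-methyl-3-(indol-5-yl)acrolein, while C3–C6 map onto a butadiene carrying oxygen at C4 and a leaving group at C6. A [4+2] cycloaddition then closes the ring, creates the quaternary carbon and both stereocentres, and leaves a formyl group on C1 for the arm.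

## Retrosynthesis

Throughout, tosyl means 4-methylbenzenesulfonyl, and ring atoms are numbered as in the target (C1 quaternary, C2 aryl-bearing, C3=C4).

**Tert-prenyl groups last (25 ⇒ 24 ⇒ 20 + 22).** The two indole C3–C(CH3)2 bonds are cut. The vinyl groups are incompatible with the diimide and Heck steps that the core needs, so they come last. A cobalt-complexed tertiary propargyl cation can bond only through its tertiary carbon, which an allyl cation would not do. This leads to dialkyne 24 and, one step further back, to the bare bisindole 20 and the alkyne complex 22, removing ten carbons and two quaternary centres. The forward reactions must be C3-selective on NH indoles, spare two other alkenes, and stop the final hydrogenation at the alkene.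

**Styryl arm (20 ⇒ 19 ⇒ 17 + 18).** The bond between C5 of indole A and the ethenyl carbon is cut (Heck reaction). Cutting the C=C bond instead would need an indolylmethyl phosphorus or sulfone reagent of several steps and would leave E/Z control open. The Heck reaction gives the E alkene by mechanism and uses commercial 5-iodoindole 18 unprotected. Precursor 17 contains one indole only. The forward step must arylate the terminal carbon of a vinyl group on a quaternary centre. Hydroxide then removes the one sulfonyl group of 19.

**Vinyl group (17 ⇒ 16).** The C=C bond is cut to the aldehyde 16 by a one-carbon Wittig disconnection. The formyl group is exactly what the cycloaddition leaves on C1.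

**Ring adjustment (16 ⇒ 15 ⇒ 14 ⇒ 13 ⇒ 12 ⇒ 11).** The C4–CH3 bond is cut back to an enol triflate and then to the enone 11; the C5–C6 single bond is traced back to the enone alkene. The argument for this order is regiochemical. In 11 the γ-carbon is quaternary, so C3 is the only enolisable position and the new alkene can appear only at C3=C4. A saturated ketone would enolise toward C5. The price is diene 14, whose disubstituted alkene must be reduced in the presence of the trisubstituted one. A dioxolane (12–15) shields the formyl group from the amide base and the Grignard reagent.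

**Key disconnection (11 ⇒ 4 + 8).** C2–C3 and C1–C6 are cut in a retro-[4+2] step. A hydrocarbon diene would place the ring alkene at C4=C5, one position off. The 1-amino-3-siloxy pattern of 8 instead puts a carbonyl at C4 and a leaving group at C6, giving enone 11 after work-up. The nitrogen donor is carried as the N-benzyl methyl carbamate and not as a dialkylamine, because this is the diene class for which catalysis by cationic trivalent chromium salen complexes is established; a basic enamine-type diene would be degraded by the Lewis acid. The precursors are two achiral components, and the step delivers the ring, the quaternary carbon and both stereocentres. It asks for sufficient reactivity of a trisubstituted β-aryl enal, for one regiochemistry and for enantioface control by the catalyst.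

**Components (4 ⇒ 2 + 3 ⇒ 1; 8 ⇒ 7 ⇒ 6 ⇒ 5).** The enal C=C bond is cut to aldehyde 2 and the formyl-stabilised ylide 3. The neutral Wittig reaction is preferred to a hydroxide-mediated aldol condensation, which would endanger the N-sulfonyl group. Aldehyde 2 is the N-tosyl derivative of commercial 1. Diene 8 comes from commercial enaminone 5 by amine exchange, N-acylation and O-silylation.

## Roads not taken

**Alternative 1:** Twofold Nicholas tert-propargylation as the strategic step.
- **Cut:** the two indole C3–C(CH3)2 bonds of dialkyne A1, leading back to the unprotected bisindole core A2.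
- **Forward key step:** A2 reacts at C3 of both indoles with the cobalt-stabilised cation from the hexacarbonyldicobalt complex of 2-methylbut-3-yn-2-ol (22 in the route below); decomplexation frees A1.
- **Merits:** two identical bonds and two quaternary carbons are made in one operation on an unprotected substrate, and the tertiary attachment is guaranteed.
- **Weak points:** it is silent on the cyclohexene and on C1 and C2, so A2 must still be made by some other plan. It exposes two 3-unsubstituted indoles, a styrene and a trisubstituted alkene to a Lewis acid and then to a decomplexing oxidant. A semi-hydrogenation is still owed.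
- **Comparison:** as an end-game it is as good as anything available, and the chosen route adopts it (A1 is 24, A2 is 20). As a strategy it leaves the hard part unsolved. The chosen plan sets against it a defined origin of the ring and of both stereocentres.

**Alternative 2:** Cyclohexene closed last by keto-aldehyde McMurry coupling.
- **Cut:** the C3=C4 double bond of the N,N′-di-Boc target A3, leading back to the acyclic keto-aldehyde A4.
- **Forward key step:** low-valent titanium (TiCl3 reduced by Zn–Cu) couples the C3 aldehyde with the C4 methyl ketone of A4.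
- **Merits:** the position of the trisubstituted alkene is unambiguous, so neither the enol-triflate detour nor the diene reduction of the chosen plan is needed. The tert-prenyl groups can already be present.
- **Weak points:** the key step creates no stereocentre. C1 and C2 must be set in an open chain by a separate asymmetric method. C2 in A4 is an α-aryl aldehyde carbon and therefore epimerisable, so the trans relation can erode before the ring exists. The hindered aldehyde and the strongly reducing medium invite pinacol formation. A4 itself is a long synthesis.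
- **Comparison:** this road is better in regiochemical certainty of the alkene. The chosen plan answers with one step that gives ring, quaternary carbon and both stereocentres from two simple achiral partners, at the cost of four functional-group steps on the ring.

**Alternative 3:** Claisen ring contraction of a 2-styryl dihydropyran.
- **Cut:** the C1–C2 bond of aldehyde A5, leading back to the (Z)-styryl dihydropyran A6.
- **Forward key step:** heating A6 causes a [3,3] shift through a boat transition state that forms C1–C2, breaks the O–C4 bond and closes the cyclohexene with C3=C4(CH3) in place.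
- **Merits:** A5 has the alkene and the formyl group exactly where the chosen route has them only after five further steps. The step needs no reagent, and one C–O stereocentre is transferred to both carbon stereocentres.
- **Weak points:** the trans relation requires the Z alkene, whose aryl group must sit on the inside of the allyl unit, 1,3 to the ring methylene that is also inside. The rearrangement should therefore be slow, and Z/E isomerisation or ionisation of the tertiary allylic ether can compete at the temperature needed. A6 needs an enantiopure tertiary ether centre and a Z-styrene, neither of which is simple to make. The thermally sensitive tert-prenyl group would be carried through the pyrolysis.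
- **Comparison:** this road is clearly shorter after ring formation. The chosen plan sets against it an easily made E alkene, catalytic enantiocontrol from achiral commercial precursors, and no stereocentre that has to be prepared beforehand.

Key step: step 6

Assumption: the (S,S) antipode of the chromium salen catalyst is taken to deliver the (1R,6S) enone 11; if this β-aryl enal shows the opposite sense of induction, the (R,R) catalyst is used and nothing else changes.

## Route

Step 1
Reactants: 1 1H-indole-5-carbaldehyde
Product: 2 1-tosylindole-5-carbaldehyde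
Conditions: NaH, TsCl, THF/DMF, 0 °C to rt
Reagents that add atoms: 4-methylbenzenesulfonyl chloride, Cc1ccc(cc1)S(Cl)(=O)=O
Why: N-Sulfonylation of the sodium indolide; the sulfonyl group removes the C3 nucleophilicity that would otherwise attack the Lewis-acid-activated enal in step 6 and makes the aryl group a weaker donor toward the dienophile.

Step 2
Reactants: 2 1-tosylindole-5-carbaldehyde; 3 2-(triphenylphosphoranylidene)propanal
Product: 4 (E)-2-methyl-3-(1-tosylindol-5-yl)prop-2-enal
Conditions: toluene, 100 °C
Reagents that add atoms: none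
Why: Wittig olefination with a formyl-stabilised ylide, which is reversible up to the oxaphosphetane and therefore gives the E trisubstituted enal; the neutral medium keeps the N-sulfonyl group intact.

Step 3
Reactants: 5 (E)-4-(dimethylamino)but-3-en-2-one
Product: 6 (Z)-4-(benzylamino)but-3-en-2-one
Conditions: BnNH2, EtOH, 60 °C (loss of Me2NH)
Reagents that add atoms: benzylamine, NCc1ccccc1
Why: Amine exchange by addition–elimination on a vinylogous amide, driven by loss of volatile dimethylamine; the secondary enaminone is held Z by an N–H···O hydrogen bond.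

Step 4
Reactants: 6 (Z)-4-(benzylamino)but-3-en-2-one
Product: 7 methyl N-benzyl-N-[(1E)-3-oxobut-1-en-1-yl]carbamate
Conditions: NaN(SiMe3)2, THF, −78 °C; ClCO2Me, −78 to 0 °C
Reagents that add atoms: methyl chloroformate, COC(=O)Cl
Why: N-Acylation of the sodium salt of the vinylogous amide to the vinylogous imide; once the hydrogen bond is gone the alkene relaxes to the E geometry that the diene needs.

Step 5
Reactants: 7 methyl N-benzyl-N-[(1E)-3-oxobut-1-en-1-yl]carbamate
Product: 8 methyl N-benzyl-N-[(1E)-3-(tert-butyldimethylsilyloxy)buta-1,3-dien-1-yl]carbamate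
Conditions: KN(SiMe3)2, THF, −78 °C; TBSCl, −78 °C to rt
Reagents that add atoms: tert-butyl(chloro)dimethylsilane, CC(C)(C)[Si](C)(C)Cl
Why: Kinetic enolisation of the methyl ketone and O-silylation (silyl enol ether formation) give the 1-(acylamino)-3-siloxybutadiene, which is used without aqueous contact.

Step 6
Reactants: 4 (E)-2-methyl-3-(1-tosylindol-5-yl)prop-2-enal; 8 methyl N-benzyl-N-[(1E)-3-(tert-butyldimethylsilyloxy)buta-1,3-dien-1-yl]carbamate
Product: 11 (1R,6S)-1-methyl-4-oxo-6-(1-tosylindol-5-yl)cyclohex-2-ene-1-carbaldehyde, via silyl enol ether cycloadduct 9 (not isolated), via β-carbamoyl ketone 10 (not isolated)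
Conditions: (S,S)-(salen)CrSbF6 (5 mol %, from (salen)CrCl and AgSbF6; salen = N,N′-bis(3,5-di-tert-butylsalicylidene)cyclohexane-1,2-diamine dianion; trivalent chromium), 4 Å MS, CH2Cl2, −20 °C to rt; then aq. HF, MeCN, 0 °C to rt
Reagents that add atoms: none
Why: The cationic trivalent chromium complex binds the formyl oxygen of 4 and lowers its LUMO, and the CH2 terminus of 8, which carries the largest HOMO coefficient because the carbamate nitrogen and the siloxy group both push toward it, bonds first to the aryl-bearing β-carbon (C2–C3) while the nitrogen-bearing terminus closes onto the α-carbon (C1–C6) in a concerted, asynchronous, normal-demand [4+2] cycloaddition. The closest known reaction is the (salen)CrSbF6-catalysed Diels–Alder reaction of 1-(acylamino)-3-siloxybutadienes with α-substituted acroleins, from which 4 differs by its β-aryl group. The six-membered ring is closed by intermolecular cycloaddition, with both new σ-bonds coming from the two components. The trans relation of aryl and formyl at C2 and C1 is the E geometry of 4 carried through a suprafacial addition and is the same for endo and exo approach. The absolute configuration of both centres is set together by the catalyst, which leaves one face of the coordinated enal open; the nitrogen-bearing third centre of 9 is transient. Aqueous HF cleaves the silyl enol ether of 9 to ketone 10, which loses methyl N-benzylcarbamate by β-elimination through its enol to give enone 11. The step needs regioselectivity, secured by the 1,3-donor pattern of the diene, enantioface selectivity, secured by the catalyst, and enough rate, for which the N-sulfonyl group keeps the indole from donating into the enal and the Lewis acid offsets the β-substituent.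

Step 7
Reactants: 11 (1R,6S)-1-methyl-4-oxo-6-(1-tosylindol-5-yl)cyclohex-2-ene-1-carbaldehyde
Product: 12 (4R,5S)-4-(1,3-dioxolan-2-yl)-4-methyl-5-(1-tosylindol-5-yl)cyclohex-2-en-1-one
Conditions: Me3SiOCH2CH2OSiMe3, TMSOTf (cat.), CH2Cl2, −78 to −20 °C
Reagents that add atoms: 1,2-bis(trimethylsilyloxy)ethane, C[Si](C)(C)OCCO[Si](C)(C)C
Why: Aprotic silyl-triflate-catalysed acetalisation, which converts aldehydes into dioxolanes at low temperature while conjugated ketones do not react; the formyl group is thereby shielded from the amide base and the Grignard reagent of steps 8 and 9.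

Step 8
Reactants: 12 (4R,5S)-4-(1,3-dioxolan-2-yl)-4-methyl-5-(1-tosylindol-5-yl)cyclohex-2-en-1-one
Product: 13 (3S,4R)-4-(1,3-dioxolan-2-yl)-4-methyl-3-(1-tosylindol-5-yl)cyclohexa-1,5-dien-1-yl trifluoromethanesulfonate
Conditions: LiN(SiMe3)2, THF, −78 °C; PhNTf2, −78 to 0 °C
Reagents that add atoms: N-phenylbis(trifluoromethanesulfonimide), O=S(=O)(N(c1ccccc1)S(=O)(=O)C(F)(F)F)C(F)(F)F
Why: Enol triflate formation from the cross-conjugated lithium dienolate; the γ-carbon is quaternary, so C3 is the only enolisable position and the new alkene can form only at C3=C4, while the C2 stereocentre, β to the carbonyl, is not touched.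

Step 9
Reactants: 13 (3S,4R)-4-(1,3-dioxolan-2-yl)-4-methyl-3-(1-tosylindol-5-yl)cyclohexa-1,5-dien-1-yl trifluoromethanesulfonate
Product: 14 5-[(1S,6R)-6-(1,3-dioxolan-2-yl)-3,6-dimethylcyclohexa-2,4-dien-1-yl]-1-tosylindole
Conditions: MeMgBr, Fe(acac)3 (5 mol %), THF/NMP, −30 °C
Reagents that add atoms: methylmagnesium bromide, C[Mg]Br
Why: Iron-catalysed Kumada-type cross-coupling of an alkenyl triflate with a methyl Grignard reagent (Fe(acac)3 is a trivalent iron precatalyst), which at −30 °C is much faster than any attack of the Grignard reagent on the acetal or the sulfonamide.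

Step 10
Reactants: 14 5-[(1S,6R)-6-(1,3-dioxolan-2-yl)-3,6-dimethylcyclohexa-2,4-dien-1-yl]-1-tosylindole
Product: 15 5-[(1S,6R)-6-(1,3-dioxolan-2-yl)-3,6-dimethylcyclohex-2-en-1-yl]-1-tosylindole
Conditions: 2-O2NC6H4SO2NHNH2, Et3N, CH2Cl2, rt
Reagents that add atoms: none
Why: Diimide reduction by concerted syn transfer of H2, whose rate falls steeply with alkene substitution; the cis-disubstituted C5=C6 bond of the conjugated diene should be reduced and the trisubstituted C3=C4 bond, then isolated and slower still, should remain, with no stereocentre formed.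

Step 11
Reactants: 15 5-[(1S,6R)-6-(1,3-dioxolan-2-yl)-3,6-dimethylcyclohex-2-en-1-yl]-1-tosylindole
Product: 16 (1R,2S)-1,4-dimethyl-2-(1-tosylindol-5-yl)cyclohex-3-ene-1-carbaldehyde
Conditions: 2 M aq. HCl, THF, 45 °C
Reagents that add atoms: water, O
Why: Acid-catalysed acetal hydrolysis; the aldehyde has no α-hydrogen, so C1 cannot epimerise, and dilute acid at this temperature should leave the trisubstituted alkene in place.

Step 12
Reactants: 16 (1R,2S)-1,4-dimethyl-2-(1-tosylindol-5-yl)cyclohex-3-ene-1-carbaldehyde
Product: 17 5-[(1R,6S)-6-ethenyl-3,6-dimethylcyclohex-2-en-1-yl]-1-tosylindole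
Conditions: Ph3PCH3Br, KOtBu, THF, 0 °C to rt
Reagents that add atoms: methyltriphenylphosphonium bromide, C[P+](c1ccccc1)(c1ccccc1)c1ccccc1.[Br-]
Why: Wittig methylenation; the small non-stabilised ylide adds even to aldehydes on quaternary carbons, and no stereochemical question arises.

Step 13
Reactants: 17 5-[(1R,6S)-6-ethenyl-3,6-dimethylcyclohex-2-en-1-yl]-1-tosylindole; 18 5-iodo-1H-indole
Product: 19 5-[(E)-2-[(1S,2R)-1,4-dimethyl-2-(1-tosylindol-5-yl)cyclohex-3-en-1-yl]ethenyl]-1H-indole
Conditions: Pd(OAc)2 (5 mol %), Bu4NCl, NaHCO3, DMF, 80 °C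
Reagents that add atoms: none
Why: Heck reaction under ligand-free phase-transfer conditions; the aryl group adds to the terminal carbon because the internal one is neopentyl-like, syn β-hydride elimination can use only the benzylic hydrogen and gives the E alkene, and the quaternary C1 rules out chain walking.

Step 14
Reactants: 19 5-[(E)-2-[(1S,2R)-1,4-dimethyl-2-(1-tosylindol-5-yl)cyclohex-3-en-1-yl]ethenyl]-1H-indole
Product: 20 5-[(E)-2-[(1S,2R)-2-(1H-indol-5-yl)-1,4-dimethylcyclohex-3-en-1-yl]ethenyl]-1H-indole
Conditions: KOH, MeOH/THF/H2O, 65 °C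
Reagents that add atoms: none
Why: Nucleophilic N-desulfonylation (hydroxide attacks sulfur, the indolide leaves); nothing else in 19 is base-sensitive, and the free NH indoles are needed for C3 nucleophilicity in step 16.

Step 15
Reactants: 21 2-methylbut-3-yn-2-ol
Product: 22 hexacarbonyl[μ-(2-methylbut-3-yn-2-ol)]dicobalt (Co–Co)
Conditions: Co2(CO)8, CH2Cl2, rt (loss of 2 CO)
Reagents that add atoms: octacarbonyldicobalt, O=C=[Co](=C=O)(=C=O)(=C=O)[Co](=C=O)(=C=O)(=C=O)=C=O
Why: Alkyne complexation: the triple bond displaces two carbonyl ligands of zerovalent Co2(CO)8 and bridges the Co–Co bond.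

Step 16
Reactants: 20 5-[(E)-2-[(1S,2R)-2-(1H-indol-5-yl)-1,4-dimethylcyclohex-3-en-1-yl]ethenyl]-1H-indole; 22 hexacarbonyl[μ-(2-methylbut-3-yn-2-ol)]dicobalt (Co–Co)
Product: 24 3-(2-methylbut-3-yn-2-yl)-5-[(E)-2-[(1S,2R)-1,4-dimethyl-2-[3-(2-methylbut-3-yn-2-yl)-1H-indol-5-yl]cyclohex-3-en-1-yl]ethenyl]-1H-indole, via bis(hexacarbonyldicobalt) complex 23 (not isolated)
Conditions: BF3·OEt2, CH2Cl2, −40 to 0 °C; aq. NaHCO3 wash; then Me3NO·2H2O, THF, rt
Reagents that add atoms: none
Why: Nicholas reaction: BF3 ionises 22 to the cobalt-stabilised tertiary propargyl cation, which substitutes the most nucleophilic position, C3, of each NH indole (electrophilic aromatic substitution); cobalt blocks the allenyl mode, so only the tertiary carbon bonds, and the amine N-oxide then oxidises off the carbonyl ligands and frees the alkynes under conditions mild enough for NH indoles.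

Step 17
Reactants: 24 3-(2-methylbut-3-yn-2-yl)-5-[(E)-2-[(1S,2R)-1,4-dimethyl-2-[3-(2-methylbut-3-yn-2-yl)-1H-indol-5-yl]cyclohex-3-en-1-yl]ethenyl]-1H-indole
Product: 25 3-(2-methylbut-3-en-2-yl)-5-[(E)-2-[(1S,2R)-1,4-dimethyl-2-[3-(2-methylbut-3-en-2-yl)-1H-indol-5-yl]cyclohex-3-en-1-yl]ethenyl]-1H-indole
Conditions: H2 (1 atm), Pd/CaCO3–Pb(OAc)2 (Lindlar catalyst), quinoline, EtOAc, rt
Reagents that add atoms: none
Why: Lindlar semi-hydrogenation; the poisoned palladium surface binds alkynes far more strongly than alkenes, so the two terminal alkynes should be reduced to vinyl groups while the styryl, ring and new vinyl alkenes remain.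

## Compound list

1 | 1H-indole-5-carbaldehyde | O=Cc1ccc2[nH]ccc2c1 | starting material
2 | 1-tosylindole-5-carbaldehyde | O=Cc1ccc2c(c1)ccn2S(=O)(=O)c1ccc(C)cc1 | intermediate
3 | 2-(triphenylphosphoranylidene)propanal | CC(C=O)=P(c1ccccc1)(c1ccccc1)c1ccccc1 | starting material
4 | (E)-2-methyl-3-(1-tosylindol-5-yl)prop-2-enal | O=C/C(C)=C/c1ccc2c(c1)ccn2S(=O)(=O)c1ccc(C)cc1 | intermediate
5 | (E)-4-(dimethylamino)but-3-en-2-one | CN(C)/C=C/C(C)=O | starting material
6 | (Z)-4-(benzylamino)but-3-en-2-one | CC(=O)/C=C\NCc1ccccc1 | intermediate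
7 | methyl N-benzyl-N-[(1E)-3-oxobut-1-en-1-yl]carbamate | CC(=O)/C=C/N(Cc1ccccc1)C(=O)OC | intermediate
8 | methyl N-benzyl-N-[(1E)-3-(tert-butyldimethylsilyloxy)buta-1,3-dien-1-yl]carbamate | C=C(O[Si](C)(C)C(C)(C)C)/C=C/N(Cc1ccccc1)C(=O)OC | intermediate
9 | methyl N-benzyl-N-[3-(tert-butyldimethylsilyloxy)-6-formyl-6-methyl-5-(1-tosylindol-5-yl)cyclohex-2-en-1-yl]carbamate, nitrogen cis and aryl trans to formyl (not isolated) | O=C[C@]1(C)[C@H](N(Cc2ccccc2)C(=O)OC)C=C(O[Si](C)(C)C(C)(C)C)C[C@H]1c1ccc2c(c1)ccn2S(=O)(=O)c1ccc(C)cc1 | intermediate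
10 | methyl N-benzyl-N-[2-formyl-2-methyl-5-oxo-3-(1-tosylindol-5-yl)cyclohexyl]carbamate, nitrogen cis and aryl trans to formyl (not isolated) | O=C[C@]1(C)[C@H](N(Cc2ccccc2)C(=O)OC)CC(=O)C[C@H]1c1ccc2c(c1)ccn2S(=O)(=O)c1ccc(C)cc1 | intermediate
11 | (1R,6S)-1-methyl-4-oxo-6-(1-tosylindol-5-yl)cyclohex-2-ene-1-carbaldehyde | O=C[C@]1(C)C=CC(=O)C[C@H]1c1ccc2c(c1)ccn2S(=O)(=O)c1ccc(C)cc1 | intermediate
12 | (4R,5S)-4-(1,3-dioxolan-2-yl)-4-methyl-5-(1-tosylindol-5-yl)cyclohex-2-en-1-one | O1CCOC1[C@]1(C)C=CC(=O)C[C@H]1c1ccc2c(c1)ccn2S(=O)(=O)c1ccc(C)cc1 | intermediate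
13 | (3S,4R)-4-(1,3-dioxolan-2-yl)-4-methyl-3-(1-tosylindol-5-yl)cyclohexa-1,5-dien-1-yl trifluoromethanesulfonate | O1CCOC1[C@]1(C)C=CC(OS(=O)(=O)C(F)(F)F)=C[C@H]1c1ccc2c(c1)ccn2S(=O)(=O)c1ccc(C)cc1 | intermediate
14 | 5-[(1S,6R)-6-(1,3-dioxolan-2-yl)-3,6-dimethylcyclohexa-2,4-dien-1-yl]-1-tosylindole | O1CCOC1[C@]1(C)C=CC(C)=C[C@H]1c1ccc2c(c1)ccn2S(=O)(=O)c1ccc(C)cc1 | intermediate
15 | 5-[(1S,6R)-6-(1,3-dioxolan-2-yl)-3,6-dimethylcyclohex-2-en-1-yl]-1-tosylindole | O1CCOC1[C@]1(C)CCC(C)=C[C@H]1c1ccc2c(c1)ccn2S(=O)(=O)c1ccc(C)cc1 | intermediate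
16 | (1R,2S)-1,4-dimethyl-2-(1-tosylindol-5-yl)cyclohex-3-ene-1-carbaldehyde | O=C[C@]1(C)CCC(C)=C[C@H]1c1ccc2c(c1)ccn2S(=O)(=O)c1ccc(C)cc1 | intermediate
17 | 5-[(1R,6S)-6-ethenyl-3,6-dimethylcyclohex-2-en-1-yl]-1-tosylindole | C=C[C@]1(C)CCC(C)=C[C@H]1c1ccc2c(c1)ccn2S(=O)(=O)c1ccc(C)cc1 | intermediate
18 | 5-iodo-1H-indole | Ic1ccc2[nH]ccc2c1 | starting material
19 | 5-[(E)-2-[(1S,2R)-1,4-dimethyl-2-(1-tosylindol-5-yl)cyclohex-3-en-1-yl]ethenyl]-1H-indole | [nH]1ccc2cc(/C=C/[C@]3(C)CCC(C)=C[C@H]3c3ccc4c(c3)ccn4S(=O)(=O)c3ccc(C)cc3)ccc12 | intermediate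
20 | 5-[(E)-2-[(1S,2R)-2-(1H-indol-5-yl)-1,4-dimethylcyclohex-3-en-1-yl]ethenyl]-1H-indole | [nH]1ccc2cc(/C=C/[C@]3(C)CCC(C)=C[C@H]3c3ccc4[nH]ccc4c3)ccc12 | intermediate
21 | 2-methylbut-3-yn-2-ol | CC(C)(O)C#C | starting material
22 | hexacarbonyl[μ-(2-methylbut-3-yn-2-ol)]dicobalt (Co–Co) | CC(C)(O)C12[CH]3[Co]1(=C=O)(=C=O)(=C=O)[Co]23(=C=O)(=C=O)=C=O | intermediate
23 | bis(hexacarbonyldicobalt) complex of 24, one Co2(CO)6 unit on each alkyne (not isolated) | O=C=[Co]12(=C=O)(=C=O)[CH]3C1(C(C)(C)c1c[nH]c4ccc(/C=C/[C@]5(C)CCC(C)=C[C@H]5c5ccc6[nH]cc(C(C)(C)C78[CH]9[Co]7(=C=O)(=C=O)(=C=O)[Co]89(=C=O)(=C=O)=C=O)c6c5)cc14)[Co]23(=C=O)(=C=O)=C=O | intermediate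
24 | 3-(2-methylbut-3-yn-2-yl)-5-[(E)-2-[(1S,2R)-1,4-dimethyl-2-[3-(2-methylbut-3-yn-2-yl)-1H-indol-5-yl]cyclohex-3-en-1-yl]ethenyl]-1H-indole | C#CC(C)(C)c1c[nH]c2ccc(/C=C/[C@]3(C)CCC(C)=C[C@H]3c3ccc4[nH]cc(C(C)(C)C#C)c4c3)cc12 | intermediate
25 | 3-(2-methylbut-3-en-2-yl)-5-[(E)-2-[(1S,2R)-1,4-dimethyl-2-[3-(2-methylbut-3-en-2-yl)-1H-indol-5-yl]cyclohex-3-en-1-yl]ethenyl]-1H-indole | C=CC(C)(C)c1c[nH]c2ccc(/C=C/[C@]3(C)CCC(C)=C[C@H]3c3ccc4[nH]cc(C(C)(C)C=C)c4c3)cc12 | target

## Step count and least certain steps

Total: 17 steps. Longest linear sequence: 14 steps (steps 3–14, 16 and 17, from 5); from 1 the sequence is 13 steps.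

**Step 6 (key step).** The cycloaddition may be too slow with an enal that is both α-methylated and β-arylated. Hydrolysis of diene 8 by traces of water, or a non-catalysed pathway at the higher temperature then needed, would take over and erode enantioface discrimination. The catalyst is established for α-substituted acroleins without a β-substituent; the aryl group hinders the β-carbon and raises the LUMO. The fallback sets out from 4 and comes back at 11, replacing catalysis by a stoichiometric auxiliary on a more electron-rich diene. (E)-4-Methoxybut-3-en-2-one is condensed with (2R,5R)-2,5-diphenylpyrrolidine to the vinylogous amide (E)-4-[(2R,5R)-2,5-diphenylpyrrolidin-1-yl]but-3-en-2-one F1. KN(SiMe3)2 and TBSCl convert F1 into the diene (E)-1-[(2R,5R)-2,5-diphenylpyrrolidin-1-yl]-3-(tert-butyldimethylsilyloxy)buta-1,3-diene F2. Heating F2 with 4 in toluene should give the cycloadduct 4-(tert-butyldimethylsilyloxy)-2-[(2R,5R)-2,5-diphenylpyrrolidin-1-yl]-1-methyl-6-(1-tosylindol-5-yl)cyclohex-3-ene-1-carbaldehyde F3; the dialkylamino donor supplies the reactivity and the C2-symmetric pyrrolidine the facial bias. Aqueous HF in MeCN then releases 11 and the auxiliary. The auxiliary antipode is subject to the same assumption as the catalyst antipode.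

**Step 10.** Diimide may attack the trisubstituted double bond as well, or reduce both alkenes, because the two belong to one conjugated diene and the C5=C6 bond is flanked by the quaternary carbon. The fallback sets out from 14 and comes back at 15; it masks the alkene that must stay, using a selectivity based on nucleophilicity instead of steric access. Buffered mCPBA epoxidises the more electron-rich trisubstituted C3=C4 bond to 5-[(1S,6R)-6-(1,3-dioxolan-2-yl)-2,3-epoxy-3,6-dimethylcyclohex-4-en-1-yl]-1-tosylindole F4 (either epoxide face). Diimide then has a single alkene to reduce and gives the saturated epoxide 5-[(1S,6R)-6-(1,3-dioxolan-2-yl)-2,3-epoxy-3,6-dimethylcyclohexyl]-1-tosylindole F5. Deoxygenation with the low-valent tungsten chloride made from WCl6 and n-BuLi restores the alkene at the same position to give 15.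

**Step 13.** Carbopalladation of a vinyl group on a quaternary carbon may be slow, so that reductive deiodination of 18 and catalyst precipitation compete, and some arylation at the internal carbon cannot be excluded. The fallback sets out from 16 and comes back at 19, bypassing 17. Takai olefination of 16 (CHI3 and CrCl2, a divalent chromium salt) gives the vinyl iodide 5-[(1R,6R)-6-[(E)-2-iodoethenyl]-3,6-dimethylcyclohex-2-en-1-yl]-1-tosylindole F6. Suzuki–Miyaura coupling of F6 with (1H-indol-5-yl)boronic acid (Pd(PPh3)4, aq. K2CO3, dioxane) then forms the same aryl–vinyl bond with retention of the E geometry.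

**Step 16.** The second alkylation may stall. The Lewis acid may also oligomerise the 3-unsubstituted indoles or let the cation add to the ring alkene, and the indoles may be oxidised during decomplexation. The fallback sets out from 20 and comes back at 25, replacing steps 16 and 17 by halogen-based cross-coupling. Iodine and KOH in DMF followed by TsCl give 3-iodo-5-[(E)-2-[(1S,2R)-2-(3-iodo-1-tosylindol-5-yl)-1,4-dimethylcyclohex-3-en-1-yl]ethenyl]-1-tosylindole F7. A γ-selective Suzuki–Miyaura coupling with 3-methylbut-2-enylboronic acid pinacol ester (Pd(OAc)2, a γ-directing biarylphosphine, K3PO4) joins the tertiary allyl carbon to C3 of both indoles and gives the N,N′-ditosyl derivative of the target F8. KOH in MeOH/THF then removes both sulfonyl groups.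

## Further compounds

F1 | step 6 | (E)-4-[(2R,5R)-2,5-diphenylpyrrolidin-1-yl]but-3-en-2-one | CC(=O)/C=C/N1[C@@H](c2ccccc2)CC[C@@H]1c1ccccc1
F2 | step 6 | (E)-1-[(2R,5R)-2,5-diphenylpyrrolidin-1-yl]-3-(tert-butyldimethylsilyloxy)buta-1,3-diene | C=C(O[Si](C)(C)C(C)(C)C)/C=C/N1[C@@H](c2ccccc2)CC[C@@H]1c1ccccc1
F3 | step 6 | 4-(tert-butyldimethylsilyloxy)-2-[(2R,5R)-2,5-diphenylpyrrolidin-1-yl]-1-methyl-6-(1-tosylindol-5-yl)cyclohex-3-ene-1-carbaldehyde, nitrogen cis and aryl trans to formyl | O=C[C@]1(C)[C@H](N2[C@@H](c3ccccc3)CC[C@@H]2c2ccccc2)C=C(O[Si](C)(C)C(C)(C)C)C[C@H]1c1ccc2c(c1)ccn2S(=O)(=O)c1ccc(C)cc1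
F4 | step 10 | 5-[(1S,6R)-6-(1,3-dioxolan-2-yl)-2,3-epoxy-3,6-dimethylcyclohex-4-en-1-yl]-1-tosylindole (either epoxide face) | O1CCOC1[C@]1(C)C=CC2(C)OC2[C@H]1c1ccc2c(c1)ccn2S(=O)(=O)c1ccc(C)cc1
F5 | step 10 | 5-[(1S,6R)-6-(1,3-dioxolan-2-yl)-2,3-epoxy-3,6-dimethylcyclohexyl]-1-tosylindole (either epoxide face) | O1CCOC1[C@]1(C)CCC2(C)OC2[C@H]1c1ccc2c(c1)ccn2S(=O)(=O)c1ccc(C)cc1
F6 | step 13 | 5-[(1R,6R)-6-[(E)-2-iodoethenyl]-3,6-dimethylcyclohex-2-en-1-yl]-1-tosylindole | I/C=C/[C@]1(C)CCC(C)=C[C@H]1c1ccc2c(c1)ccn2S(=O)(=O)c1ccc(C)cc1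
F7 | step 16 | 3-iodo-5-[(E)-2-[(1S,2R)-2-(3-iodo-1-tosylindol-5-yl)-1,4-dimethylcyclohex-3-en-1-yl]ethenyl]-1-tosylindole | Cc1ccc(cc1)S(=O)(=O)n1cc(I)c2cc(/C=C/[C@]3(C)CCC(C)=C[C@H]3c3ccc4c(c3)c(I)cn4S(=O)(=O)c3ccc(C)cc3)ccc12
F8 | step 16 | 3-(2-methylbut-3-en-2-yl)-5-[(E)-2-[(1S,2R)-1,4-dimethyl-2-[3-(2-methylbut-3-en-2-yl)-1-tosylindol-5-yl]cyclohex-3-en-1-yl]ethenyl]-1-tosylindole | Cc1ccc(cc1)S(=O)(=O)n1cc(C(C)(C)C=C)c2cc(/C=C/[C@]3(C)CCC(C)=C[C@H]3c3ccc4c(c3)c(C(C)(C)C=C)cn4S(=O)(=O)c3ccc(C)cc3)ccc12
A1 | alternative 1 | 3-(2-methylbut-3-yn-2-yl)-5-[(E)-2-[(1S,2R)-1,4-dimethyl-2-[3-(2-methylbut-3-yn-2-yl)-1H-indol-5-yl]cyclohex-3-en-1-yl]ethenyl]-1H-indole | C#CC(C)(C)c1c[nH]c2ccc(/C=C/[C@]3(C)CCC(C)=C[C@H]3c3ccc4[nH]cc(C(C)(C)C#C)c4c3)cc12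
A2 | alternative 1 | 5-[(E)-2-[(1S,2R)-2-(1H-indol-5-yl)-1,4-dimethylcyclohex-3-en-1-yl]ethenyl]-1H-indole | [nH]1ccc2cc(/C=C/[C@]3(C)CCC(C)=C[C@H]3c3ccc4[nH]ccc4c3)ccc12
A3 | alternative 2 | N,N′-bis(tert-butoxycarbonyl) derivative of the target | C=CC(C)(C)c1cn(C(=O)OC(C)(C)C)c2ccc(/C=C/[C@]3(C)CCC(C)=C[C@H]3c3ccc4n(C(=O)OC(C)(C)C)cc(C(C)(C)C=C)c4c3)cc12
A4 | alternative 2 | (2R,3S)-3-methyl-6-oxo-2-Ar-3-[(E)-2-Ar-ethenyl]heptanal, Ar = 1-(tert-butoxycarbonyl)-3-(2-methylbut-3-en-2-yl)indol-5-yl | O=C[C@@H](c1ccc2c(c1)c(C(C)(C)C=C)cn2C(=O)OC(C)(C)C)[C@](C)(/C=C/c1ccc2c(c1)c(C(C)(C)C=C)cn2C(=O)OC(C)(C)C)CCC(C)=O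
A5 | alternative 3 | (1R,2S)-1,4-dimethyl-2-[3-(2-methylbut-3-en-2-yl)-1-tosylindol-5-yl]cyclohex-3-ene-1-carbaldehyde | O=C[C@]1(C)CCC(C)=C[C@H]1c1ccc2c(c1)c(C(C)(C)C=C)cn2S(=O)(=O)c1ccc(C)cc1
A6 | alternative 3 | (2S)-2,5-dimethyl-2-[(Z)-2-[3-(2-methylbut-3-en-2-yl)-1-tosylindol-5-yl]ethenyl]-3,4-dihydro-2H-pyran | CC1=CO[C@](C)(/C=C\c2ccc3c(c2)c(C(C)(C)C=C)cn3S(=O)(=O)c2ccc(C)cc2)CC1
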